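The two adjacent bonds on benzene ring B of the chromene, C6–C(acyl) and C7–O, are disconnected to a 6,7-aryne and isobutyric acid. The key step exploits the ortho relationship between the C6 isobutyryl carbon and the C7 hydroxyl oxygen. Insertion of the aryne into the acyl C–O bond of the acid sets both at once, with no C6/C8 acylation ambiguity. The precursor is a 2,2-dimethyl-2H-chromene (pyran ring A fused to ring B) with SiMe3 on C6, triflate on C7 and a MOM ether on C5. It is made from a chromanone whose chelated 5-OH distinguishes O5 from O7. Afterwards C8 is linked through CH2 to isobutyrylfilicinic acid (ring C).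

Key step: step 8

Remark (assumption): ring C of the target is written as one enol tautomer of an acylfilicinic acid; the tautomers interconvert and the route addresses the compound as such. Chromene numbering (O1, C2, C3, C4, C4a, C5–C8, C8a) is used throughout. The target has no stereocentre.

Step 1
Reactants: 1 phloroglucinol; 2 3-methylbut-2-enoic acid
Product: 3 5,7-dihydroxy-2,2-dimethylchroman-4-one
Conditions: P2O5, MeSO3H, 70 °C
Reagents that add atoms: none
Why: Friedel–Crafts acylation of the symmetric triol by the acylium ion of 2, followed by intramolecular oxa-Michael closure of the aryl enone, should give the chromanone without any regiochemical question.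

Step 2
Reactants: 3 5,7-dihydroxy-2,2-dimethylchroman-4-one
Product: 4 5-hydroxy-2,2-dimethyl-4-oxochroman-7-yl diethylcarbamate
Conditions: Et2NCOCl, K2CO3, MeCN, reflux
Reagents that add atoms: diethylcarbamoyl chloride, CCN(CC)C(=O)Cl
Why: In this O-carbamoylation the 5-OH is locked in a hydrogen bond to the C4 carbonyl, so the more acidic, unchelated 7-OH should be the one acylated.

Step 3
Reactants: 4 5-hydroxy-2,2-dimethyl-4-oxochroman-7-yl diethylcarbamate
Product: 5 5-(methoxymethoxy)-2,2-dimethyl-4-oxochroman-7-yl diethylcarbamate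
Conditions: NaH, DMF, 0 °C; MOMCl, 0 °C to rt
Reagents that add atoms: chloromethyl methyl ether, COCCl
Why: Williamson-type O-alkylation of the preformed sodium phenoxide overcomes the chelation of the 5-OH, and the tertiary carbamate is inert to NaH at this temperature.

Step 4
Reactants: 5 5-(methoxymethoxy)-2,2-dimethyl-4-oxochroman-7-yl diethylcarbamate
Product: 7 5-(methoxymethoxy)-2,2-dimethyl-2H-chromen-7-yl diethylcarbamate, via chroman-4-ol 6 (not isolated)
Conditions: NaBH4, MeOH–THF, 0 °C; crude 6, MsCl, Et3N, CH2Cl2, 0 °C to rt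
Reagents that add atoms: none
Why: Borohydride reduction gives a benzylic alcohol on an ortho/para-dioxygenated ring whose mesylate should ionise and lose a proton (E1 dehydration) under non-acidic conditions that spare the MOM acetal, giving the conjugated 2H-chromene.

Step 5
Reactants: 7 5-(methoxymethoxy)-2,2-dimethyl-2H-chromen-7-yl diethylcarbamate
Product: 9 5-(methoxymethoxy)-2,2-dimethyl-6-(trimethylsilyl)-2H-chromen-7-yl diethylcarbamate, via C6-aryllithium 8 (not isolated)
Conditions: s-BuLi, TMEDA, THF, −78 °C; Me3SiCl, −78 °C to rt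
Reagents that add atoms: chlorotrimethylsilane, C[Si](C)(C)Cl
Why: In this directed ortho-metalation C6–H lies between the carbamate and the MOM acetal, the two strongest lithium-coordinating groups, whereas C8–H is flanked by the carbamate and only a ring ether, so lithiation and silylation should occur at C6 while the low temperature suppresses the anionic ortho-Fries shift.

Step 6
Reactants: 9 5-(methoxymethoxy)-2,2-dimethyl-6-(trimethylsilyl)-2H-chromen-7-yl diethylcarbamate
Product: 10 5-(methoxymethoxy)-2,2-dimethyl-6-(trimethylsilyl)-2H-chromen-7-ol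
Conditions: LiAlH4, THF, 0 °C to reflux; aq. potassium sodium tartrate work-up
Reagents that add atoms: none
Why: Reductive carbamate cleavage by hydride addition to the carbamate carbonyl releases the phenoxide under aprotic conditions that avoid protodesilylation of the electron-rich aryl silane and leave the acetal and the styrenic alkene untouched.

Step 7
Reactants: 10 5-(methoxymethoxy)-2,2-dimethyl-6-(trimethylsilyl)-2H-chromen-7-ol
Product: 11 5-(methoxymethoxy)-2,2-dimethyl-6-(trimethylsilyl)-2H-chromen-7-yl trifluoromethanesulfonate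
Conditions: PhNTf2, DBU, MeCN, rt to 40 °C
Reagents that add atoms: N-phenylbis(trifluoromethanesulfonimide), O=S(=O)(N(c1ccccc1)S(=O)(=O)C(F)(F)F)C(F)(F)F
Why: O-Triflation of the phenoxide with a mild triflyl donor gives the ortho-silylaryl triflate without exposing the aryl–silicon bond, the acetal or the chromene to acid.

Step 8
Reactants: 11 5-(methoxymethoxy)-2,2-dimethyl-6-(trimethylsilyl)-2H-chromen-7-yl trifluoromethanesulfonate; 12 isobutyric acid
Product: 15 1-[7-hydroxy-5-(methoxymethoxy)-2,2-dimethyl-2H-chromen-6-yl]-2-methylpropan-1-one, via 6,7-aryne 13 (not isolated), via C6-caesio aryl isobutyrate 14 (not isolated)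
Conditions: CsF (excess), 12 (slight excess), THF, 125 °C, sealed tube
Reagents that add atoms: none
Why: Fluoride attacks silicon and the incipient C6 carbanion expels the C7 triflate, releasing aryne 13 in the presence of caesium isobutyrate. The carboxylate oxygen adds to C7, the aryne carbon distal to the inductively withdrawing C5 acetal oxygen, because the negative charge then develops on C6 next to that oxygen, which is the usual regiochemistry of 3-alkoxyarynes. Aryl anion 14 attacks its own ester carbonyl through a four-membered alkoxide that opens to the chelated C7 phenoxide, so C7–O and C6–C(acyl) form on adjacent carbons in one operation. The closest known reaction type is the fluoride-induced insertion of arynes into the acyl C–O bond of carboxylic acids to give ortho-hydroxyaryl ketones. No ring is closed and no stereocentre is formed. The step needs O-attack at C7, which the C5 OMOM group secures, and acyl transfer rather than protonation of 14, which the high temperature, the near-stoichiometric acid and the excess CsF favour.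

Step 9
Reactants: 15 1-[7-hydroxy-5-(methoxymethoxy)-2,2-dimethyl-2H-chromen-6-yl]-2-methylpropan-1-one
Product: 16 1-(5,7-dihydroxy-2,2-dimethyl-2H-chromen-6-yl)-2-methylpropan-1-one
Conditions: HCl (1 M), MeOH, rt
Reagents that add atoms: none
Why: Acid-catalysed acetal cleavage should be fast for a MOM ether ortho to a ketone, and methanol traps the released one-carbon unit as dimethoxymethane, away from the nucleophilic C8.

Step 10
Reactants: 16 1-(5,7-dihydroxy-2,2-dimethyl-2H-chromen-6-yl)-2-methylpropan-1-one
Product: 17 1-{8-[(dimethylamino)methyl]-5,7-dihydroxy-2,2-dimethyl-2H-chromen-6-yl}-2-methylpropan-1-one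
Conditions: CH2=NMe2+ I−, Et3N, CH2Cl2, 0 °C to rt
Reagents that add atoms: N,N-dimethylmethyleneiminium iodide, C=[N+](C)C.[I-]
Why: In this Mannich aminomethylation C8 is the only unsubstituted carbon of ring B (ortho to 7-OH, para to 5-OH), and the preformed iminium salt avoids free formaldehyde and hence methylene-bridged homodimers.

Step 11
Reactants: 1 phloroglucinol; 18 isobutyryl chloride
Product: 19 1-(2,4,6-trihydroxyphenyl)-2-methylpropan-1-one
Conditions: AlCl3, PhNO2, 60 °C; aq. HCl work-up
Reagents that add atoms: none
Why: Friedel–Crafts acylation of the symmetric triol should stop after one acyl group because the chelated ketone deactivates the ring.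

Step 12
Reactants: 19 1-(2,4,6-trihydroxyphenyl)-2-methylpropan-1-one
Product: 20 isobutyrylfilicinic acid, 3,5-dihydroxy-4,4-dimethyl-2-(2-methylpropanoyl)cyclohexa-2,5-dien-1-one
Conditions: NaOMe, MeI (2 equiv), MeOH, 0 °C to rt
Reagents that add atoms: iodomethane, CI
Why: Dearomatising double C-methylation of the phloroglucinol polyanion at one ring carbon is the established entry to acylfilicinic acids, and limiting the methyl iodide to two equivalents should hold back over-methylation, with the under- and over-methylated congeners removed by chromatography.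

Step 13
Reactants: 17 1-{8-[(dimethylamino)methyl]-5,7-dihydroxy-2,2-dimethyl-2H-chromen-6-yl}-2-methylpropan-1-one; 20 isobutyrylfilicinic acid
Product: 22 target, 2-{[5,7-dihydroxy-2,2-dimethyl-6-(2-methylpropanoyl)-2H-chromen-8-yl]methyl}-3,5-dihydroxy-4,4-dimethyl-6-(2-methylpropanoyl)cyclohexa-2,5-dien-1-one, via ortho-quinone methide 21 (not isolated)
Conditions: PhMe, 110 °C
Reagents that add atoms: none
Why: Protonation of the Mannich base by the acidic triketone 20 and thermal loss of dimethylamine should give ortho-quinone methide 21, which is captured in a Michael addition by the single nucleophilic ring carbon of 20, and rearomatisation of ring B then gives the C8–CH2 bridge with no free formaldehyde to cause homodimers.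

Compound list
1 | phloroglucinol (benzene-1,3,5-triol) | Oc1cc(O)cc(O)c1 | starting material
2 | 3-methylbut-2-enoic acid | CC(C)=CC(=O)O | starting material
3 | 5,7-dihydroxy-2,2-dimethylchroman-4-one | CC1(C)CC(=O)c2c(O)cc(O)cc2O1 | intermediate
4 | 5-hydroxy-2,2-dimethyl-4-oxochroman-7-yl diethylcarbamate | CCN(CC)C(=O)Oc1cc(O)c2C(=O)CC(C)(C)Oc2c1 | intermediate
5 | 5-(methoxymethoxy)-2,2-dimethyl-4-oxochroman-7-yl diethylcarbamate | CCN(CC)C(=O)Oc1cc(OCOC)c2C(=O)CC(C)(C)Oc2c1 | intermediate
6 | 4-hydroxy-5-(methoxymethoxy)-2,2-dimethylchroman-7-yl diethylcarbamate (racemic) | CCN(CC)C(=O)Oc1cc(OCOC)c2C(O)CC(C)(C)Oc2c1 | intermediate (not isolated)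
7 | 5-(methoxymethoxy)-2,2-dimethyl-2H-chromen-7-yl diethylcarbamate | CCN(CC)C(=O)Oc1cc(OCOC)c2C=CC(C)(C)Oc2c1 | intermediate
8 | 6-lithio-5-(methoxymethoxy)-2,2-dimethyl-2H-chromen-7-yl diethylcarbamate | COCOc1c([Li])c(OC(=O)N(CC)CC)cc2OC(C)(C)C=Cc12 | intermediate (not isolated)
9 | 5-(methoxymethoxy)-2,2-dimethyl-6-(trimethylsilyl)-2H-chromen-7-yl diethylcarbamate | COCOc1c([Si](C)(C)C)c(OC(=O)N(CC)CC)cc2OC(C)(C)C=Cc12 | intermediate
10 | 5-(methoxymethoxy)-2,2-dimethyl-6-(trimethylsilyl)-2H-chromen-7-ol | COCOc1c([Si](C)(C)C)c(O)cc2OC(C)(C)C=Cc12 | intermediate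
11 | 5-(methoxymethoxy)-2,2-dimethyl-6-(trimethylsilyl)-2H-chromen-7-yl trifluoromethanesulfonate | COCOc1c([Si](C)(C)C)c(OS(=O)(=O)C(F)(F)F)cc2OC(C)(C)C=Cc12 | intermediate (key-step precursor)
12 | isobutyric acid | CC(C)C(=O)O | starting material
13 | 5-(methoxymethoxy)-2,2-dimethyl-6,7-didehydro-2H-chromene (6,7-aryne) | COCOC1=C2C=CC(C)(C)OC2=CC#C1 | intermediate (not isolated)
14 | 6-caesio-5-(methoxymethoxy)-2,2-dimethyl-2H-chromen-7-yl 2-methylpropanoate | COCOc1c([Cs])c(OC(=O)C(C)C)cc2OC(C)(C)C=Cc12 | intermediate (not isolated)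
15 | 1-[7-hydroxy-5-(methoxymethoxy)-2,2-dimethyl-2H-chromen-6-yl]-2-methylpropan-1-one | COCOc1c(C(=O)C(C)C)c(O)cc2OC(C)(C)C=Cc12 | intermediate (key-step product)
16 | 1-(5,7-dihydroxy-2,2-dimethyl-2H-chromen-6-yl)-2-methylpropan-1-one | CC(C)C(=O)c1c(O)cc2OC(C)(C)C=Cc2c1O | intermediate
17 | 1-{8-[(dimethylamino)methyl]-5,7-dihydroxy-2,2-dimethyl-2H-chromen-6-yl}-2-methylpropan-1-one | CC(C)C(=O)c1c(O)c(CN(C)C)c2OC(C)(C)C=Cc2c1O | intermediate
18 | isobutyryl chloride | CC(C)C(=O)Cl | starting material
19 | 1-(2,4,6-trihydroxyphenyl)-2-methylpropan-1-one | CC(C)C(=O)c1c(O)cc(O)cc1O | intermediate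
20 | isobutyrylfilicinic acid, 3,5-dihydroxy-4,4-dimethyl-2-(2-methylpropanoyl)cyclohexa-2,5-dien-1-one | CC(C)C(=O)C1=C(O)C(C)(C)C(O)=CC1=O | intermediate
21 | 5-hydroxy-2,2-dimethyl-8-methylidene-6-(2-methylpropanoyl)-2H-chromen-7(8H)-one | C=C1C(=O)C(C(=O)C(C)C)=C(O)C2=C1OC(C)(C)C=C2 | intermediate (not isolated)
22 | 2-{[5,7-dihydroxy-2,2-dimethyl-6-(2-methylpropanoyl)-2H-chromen-8-yl]methyl}-3,5-dihydroxy-4,4-dimethyl-6-(2-methylpropanoyl)cyclohexa-2,5-dien-1-one | CC(C)C(=O)C1=C(O)C(C)(C)C(O)=C(Cc2c(O)c(C(=O)C(C)C)c(O)c3c2OC(C)(C)C=C3)C1=O | target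

Total step count: 13. Longest linear sequence: 11 (steps 1–10 and 13).

Steps most likely to fail

Step 8 (key step). Proton transfer to the C6 aryl anion may outrun the acyl shift, so that the sequence stops at the O-aryl ester; carboxylate addition may also lose regiocontrol, or the acetal may be lost in the hot fluoride medium. The fallback avoids the aryne altogether; it sets out from 19 and comes back at 16. The unchelated para-hydroxyl of 19 is alkylated with 3-chloro-3-methylbut-1-yne (K2CO3, KI, acetone, reflux) to give 1-{2,6-dihydroxy-4-[(2-methylbut-3-yn-2-yl)oxy]phenyl}-2-methylpropan-1-one F1. Heating F1 in xylene at 140 °C should trigger a propargyl Claisen rearrangement, a 1,5-hydrogen shift and a 6π oxa-electrocyclisation to give 16. Because the para oxygen becomes O1 and the two ortho carbons are equivalent, the acyl group can only end on C6.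

Step 5. Deprotonation may be shared between C6 and C8, or the carbamoyl group may migrate to the lithiated carbon before silylation. The fallback fixes the site by halogenation and halogen–lithium exchange; it sets out from 4 and comes back at 9. Iodination of 4 ortho to the free chelated 5-OH (BnMe3N ICl2, CaCO3, CH2Cl2–MeOH) should give 5-hydroxy-6-iodo-2,2-dimethyl-4-oxochroman-7-yl diethylcarbamate F2. MOM protection as in step 3 gives 6-iodo-5-(methoxymethoxy)-2,2-dimethyl-4-oxochroman-7-yl diethylcarbamate F3. Reduction and dehydration as in step 4 pass through 4-hydroxy-6-iodo-5-(methoxymethoxy)-2,2-dimethylchroman-7-yl diethylcarbamate F4 to 6-iodo-5-(methoxymethoxy)-2,2-dimethyl-2H-chromen-7-yl diethylcarbamate F5. Iodine–lithium exchange on F5 (t-BuLi, THF, −78 °C) gives aryllithium 8 at a defined carbon, and Me3SiCl then gives 9.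

Step 13. Amine loss may be slow, and the quinone methide may oligomerise or add oxygen nucleophiles before the carbon nucleophile captures it. The fallback reverses the polarity of the one-carbon unit; it sets out from 16 and 20 and comes back at 22. Aqueous formaldehyde (1 equiv) with NaOH in H2O–MeOH at 0 °C to rt condenses with 20 (Knoevenagel) to a methylidene triketone, which the phenoxide of 16 captures at C8. The target is then separated from the two symmetric methylene-bridged dimers. This fallback makes no new compound (F0).

Further compounds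
F1 | step 8 | 1-{2,6-dihydroxy-4-[(2-methylbut-3-yn-2-yl)oxy]phenyl}-2-methylpropan-1-one | CC(C)C(=O)c1c(O)cc(OC(C)(C)C#C)cc1O
F2 | step 5 | 5-hydroxy-6-iodo-2,2-dimethyl-4-oxochroman-7-yl diethylcarbamate | CCN(CC)C(=O)Oc1cc2OC(C)(C)CC(=O)c2c(O)c1I
F3 | step 5 | 6-iodo-5-(methoxymethoxy)-2,2-dimethyl-4-oxochroman-7-yl diethylcarbamate | CCN(CC)C(=O)Oc1cc2OC(C)(C)CC(=O)c2c(OCOC)c1I
F4 | step 5 | 4-hydroxy-6-iodo-5-(methoxymethoxy)-2,2-dimethylchroman-7-yl diethylcarbamate (racemic) | CCN(CC)C(=O)Oc1cc2OC(C)(C)CC(O)c2c(OCOC)c1I
F5 | step 5 | 6-iodo-5-(methoxymethoxy)-2,2-dimethyl-2H-chromen-7-yl diethylcarbamate | CCN(CC)C(=O)Oc1cc2OC(C)(C)C=Cc2c(OCOC)c1I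
F0 | step 13 | none | none
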